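What is left of the solid reagent at the asked time is our concern in alder, where a single-handed catalyst and a solid reagent that starts undissolved make left-handed product from a racemate.

common to all: catalyst 11 mol%

| run | left-handed substrate | right-handed substrate | solid reagent | remark | time |
|---|---|---|---|---|---|
| alder | 0.20 M | 0.20 M | 2.5 equiv | the very flask that is asked about, followed so far |  |
| birch | 0.30 M | 0.30 M | 2.5 equiv | run made earlier |  |
| flask | 0.20 M | 0.20 M | 2.50 equiv |  | 12 h |

| alder: time / min | alder: left-handed product / % | birch: time / h | birch: left-handed product / % |
|---|---|---|---|
| 15.0 | 0 | 2.00 | 2.6 |
| 30.0 | 0.2 | 4.00 | 5.5 |
| 40.0 | 0.4 | 6.00 | 9.0 |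
| 60.0 | 0.8 | 8.00 | 12.1 |

(scatter of a reading: 0.3 percentage points)

- catalyst is single-handed; left-handed substrate and right-handed substrate are mirror images of each other, charged as a racemate, each of them at the stated concentration
- given per volume of solution although it is solid: solid reagent
- the analysis behind the earlier runs scatters by 0.3 percentage points, standard deviation
- at the start none of the solid reagent is in solution

1. how much left-handed product there is at 12 h, in percent of the left-handed substrate and right-handed substrate together charged
2. the change that raises the amount of left-handed product at 12 h, in percent of the left-handed substrate and right-handed substrate together charged most ("none" if none brings more than 2 percentage points) (autumn / summer / midnight / none)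
3. amount of left-handed product at 12 h, in percent of the left-handed substrate and right-handed substrate together charged, after midnight

- autumn: doubling the dissolution coefficient of the solid reagent, all else as stated
- summer: doubling the solubility of the solid reagent, all else as stated
- midnight: doubling the amount of catalyst, all else as stated

We order the clocks of alder, fastest first. Birch gains 0.0158 h⁻¹ of the charge between its first and last readings, and that line, taken back, reaches zero at a lag of 21.5 min. We take the same fractional rate for alder, because its 0.8% at 60.0 min lies within the scatter of the 1.01% this line gives. At that rate the left-handed substrate, 50.0% of the charge, lasts 31.6 h. The solid reagent, 125% of the same charge, lasts 78.9 h at one reagent per product. This reagent clock, the reagent charge divided by the rate of product formation, is our slowest rung.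

So in alder the lag is over long before 12 h, and the clock has run 15.2% by then. Our straight line reaches 18.4%, with the reagent stock apparently ample.

The forecast gives 17.5%, a little below our line, names midnight as best, with 32% after it, and holds that “the run is turnover-limited rather than dissolution-limited”.

The simulation of alder gives 16.7%. The best change is summer, gaining 13 percentage points, against 8.8 points for autumn and 8.1 points for midnight, which ends at 24.7%.

    partner + catalyst + left-handed substrate → catalyst + left-handed product (k = 100 M⁻² h⁻¹)
    partner → decomposed reagent (k = 0.680 h⁻¹)
    partner + catalyst + right-handed substrate → catalyst + right-handed product (k = 16.0 M⁻² h⁻¹)
    solid reagent ⇌ partner, rate k4*(cs4 - [partner]) while solid is left; crystals form when [partner] > cs4 (solubility = 0.0650 M, k = 0.350 h⁻¹)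
    left-handed substrate ⇌ right-handed substrate (k = 0.180 h⁻¹)

The reagent clock reckoned 15.2% of the solid reagent spent in alder by 12 h, yet 42.4% of it has left the solid. At that time the partner's half-life is 1.0 h by decomposition and 2.0 h by conversion to left-handed product, so it decomposes twice as fast as it forms that product. For a neighbour flask, alder read at 30 h, the clock gives 38.0% spent. The computed flask holds 0% of the solid reagent, the limiting reagent there, and 37.5% left-handed product.

All runs were computed on assumed constants.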